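**Retrosynthetic overview**

- Ring A is a benzene-1,3-diol whose only carbon substituent, the C17 chain, sits at C5, meta to the oxygens on C1 and C3. This is the oxidation pattern of a 5-alkylcyclohexane-1,3-dione, so ring A (the only ring) is built last on the finished chain and then dehydrogenated (tris-silylation, DDQ, fluoride).
- Ring A comes from a [3+3] Michael–Claisen annulation of dimethyl malonate with (3E,12Z,19S)-19-hydroxyhenicosa-3,12-dien-2-one (C4–C5 first, then C2–C3), with saponification and decarboxylation in the same flask.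
- The enone comes from an acetonylidene Wittig reaction on (9Z,16S)-16-hydroxyoctadec-9-enal, itself made by primary-selective oxidation of the C18 ene-diol.
- The (Z)-alkene comes from a lithium-free Wittig reaction between the ylide of (9-hydroxynonyl)triphenylphosphonium bromide and (7S)-7-hydroxynonanal. The carbinol stereocentre is taken from (S)-1,2-epoxybutane, opened at CH2 by hex-5-enylmagnesium bromide and then ozonized; no protecting group is used before the ring is made.

Key step: step 7

Remark: (S)-1,2-epoxybutane is the only source of chirality; ring carbon C5 of compounds 19 and 20 is a transient stereocentre (both epimers, left unspecified in the SMILES) that disappears on aromatization.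

**Step 1**
Reactants: 1 (S)-1,2-epoxybutane; 2 6-bromohex-1-ene
Product: 4 (3S)-dec-9-en-3-ol, via hex-5-enylmagnesium bromide 3 (not isolated)
Conditions: Mg, THF, 20 °C; then CuI (10 mol %), 1, THF, −30 °C to 0 °C; aq NH4Cl
Reagents that add atoms: none
Why: Copper-catalysed SN2 opening of a monosubstituted epoxide by a primary Grignard reagent should occur at the unsubstituted CH2, so the C–O bond at the stereocentre is untouched and the S configuration of 1 is carried into 4 (the descriptor stays S because the new chain outranks ethyl).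

**Step 2**
Reactants: 4 (3S)-dec-9-en-3-ol
Product: 6 (7S)-7-hydroxynonanal, via ozonide 5 (not isolated)
Conditions: O3, CH2Cl2, −78 °C; then PPh3, −78 °C to 20 °C
Reagents that add atoms: ozone, O=[O+][O-]
Why: Ozonolysis (Criegee mechanism) of the terminal alkene with reductive cleavage of the ozonide should give the aldehyde, the free secondary alcohol and its remote stereocentre being inert to ozone and PPh3.

**Step 3**
Reactants: 7 9-bromononan-1-ol
Product: 8 (9-hydroxynonyl)triphenylphosphonium bromide
Conditions: PPh3, MeCN, reflux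
Reagents that add atoms: triphenylphosphine, c1ccc(cc1)P(c1ccccc1)c1ccccc1
Why: SN2 quaternization of triphenylphosphine by a primary alkyl bromide is a standard phosphonium salt synthesis and tolerates the free hydroxyl.

**Step 4**
Reactants: 8 (9-hydroxynonyl)triphenylphosphonium bromide; 6 (7S)-7-hydroxynonanal
Product: 10 (9Z,16S)-octadec-9-ene-1,16-diol, via sodium alkoxide ylide 9 (not isolated)
Conditions: 8 (2.2 equiv), NaN(SiMe3)2 (4.4 equiv), THF, 0 °C; then 6, −78 °C to 20 °C; aq NH4Cl
Reagents that add atoms: none
Why: A Wittig reaction of a non-stabilized ylide under lithium-free conditions should pass through the kinetically formed cis-oxaphosphetane and give the (Z)-alkene, the excess of ylide absorbing proton transfer from the hydroxyl of 6 as in Wittig reactions of lactols.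

**Step 5**
Reactants: 10 (9Z,16S)-octadec-9-ene-1,16-diol
Product: 11 (9Z,16S)-16-hydroxyoctadec-9-enal
Conditions: TEMPO (10 mol %), PhI(OAc)2 (1.1 equiv), CH2Cl2, 20 °C
Reagents that add atoms: none
Why: The oxoammonium-mediated TEMPO/PhI(OAc)2 oxidation discriminates sterically in favour of the primary alcohol and should stop at the aldehyde, leaving the secondary carbinol and the (Z)-alkene untouched.

**Step 6**
Reactants: 11 (9Z,16S)-16-hydroxyoctadec-9-enal; 12 1-(triphenylphosphoranylidene)propan-2-one
Product: 13 (3E,12Z,19S)-19-hydroxyhenicosa-3,12-dien-2-one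
Conditions: 12 (1.3 equiv), THF, reflux
Reagents that add atoms: none
Why: A Wittig reaction of the stabilized acetonylidene ylide is reversible up to the oxaphosphetane and should deliver the (E)-enone under neutral conditions that affect neither the free alcohol nor the (Z)-alkene.

**Step 7**
Reactants: 13 (3E,12Z,19S)-19-hydroxyhenicosa-3,12-dien-2-one; 14 dimethyl malonate
Product: 18 5-[(8Z,15S)-15-hydroxyheptadec-8-en-1-yl]cyclohexane-1,3-dione, via malonate Michael adduct 15 (not isolated), via cyclic keto ester 16 (not isolated), via dioxo acid 17 (not isolated)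
Conditions: NaOMe (1.5 equiv), 14 (1.5 equiv), MeOH, reflux; then 2 M aq NaOH, reflux with MeOH distilled off; then HCl to pH 1, 80 °C
Reagents that add atoms: none
Why: Methoxide-generated sodiomalonate adds 1,4 to the (E)-enone to form ring bond C4–C5 (adduct 15); proton transfer then gives the enolate on the methyl side of the ketone, which acylates onto the neighbouring ester to form C2–C3 and ring A (16), and the closure is pulled through by irreversible deprotonation of the cyclic β-dicarbonyl product. The closest known reaction type is the classical one-flask Michael addition, Claisen (Dieckmann-type) condensation, saponification and decarboxylation of alk-3-en-2-ones with malonic esters to 5-alkylcyclohexane-1,3-diones. Ring A closes in a 6-(enolendo)-exo-trig mode, since both enolate carbons of the methyl ketone lie in the new ring and the ester C=O that is attacked is exocyclic to it. No stereocentre is created in 18: its C5 lies on the mirror plane of the dione, the transient centres of 15 to 17 vanish on decarboxylation, and the chain carbinol is remote from every acidic position and stays S. The step needs acylation from the methyl carbon and not from C3 of the ketone, which would give a four-membered ring, and it needs the isolated (Z)-alkene and the free secondary alcohol to be spectators, which holds because neither is acidic or electrophilic towards alkoxide, hydroxide or dilute acid at 80 °C. Methanol is distilled out before acidification so that the dione is not trapped as its vinylogous methyl ester.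

**Step 8**
Reactants: 18 5-[(8Z,15S)-15-hydroxyheptadec-8-en-1-yl]cyclohexane-1,3-dione
Product: 20 1,3-bis[(tert-butyldimethylsilyl)oxy]-5-[(8Z,15S)-15-[(tert-butyldimethylsilyl)oxy]heptadec-8-en-1-yl]cyclohexa-1,3-diene, via silyloxy enone 19 (not isolated)
Conditions: TBSOTf (3.3 equiv), Et3N (5 equiv), CH2Cl2, 0 °C to 20 °C; cold aq NaHCO3 work-up, used without storage
Reagents that add atoms: tert-butyldimethylsilyl trifluoromethanesulfonate, CC(C)(C)[Si](C)(C)OS(=O)(=O)C(F)(F)F
Why: Silyl triflate/amine soft enolization should silylate the alcohol and the enol, then silylate the vinylogous ester carbonyl of 19 to a symmetrical 1,3-bis(silyloxy)allyl cation that loses a proton from C4 or C6 (equivalent positions) to give the conjugated bis(silyloxy)diene.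

**Step 9**
Reactants: 20 1,3-bis[(tert-butyldimethylsilyl)oxy]-5-[(8Z,15S)-15-[(tert-butyldimethylsilyl)oxy]heptadec-8-en-1-yl]cyclohexa-1,3-diene
Product: 21 1,3-bis[(tert-butyldimethylsilyl)oxy]-5-[(8Z,15S)-15-[(tert-butyldimethylsilyl)oxy]heptadec-8-en-1-yl]benzene
Conditions: DDQ (1.1 equiv), 2,6-lutidine (1.5 equiv), CH2Cl2, 0 °C
Reagents that add atoms: none
Why: In this quinone dehydrogenation of a silyloxycyclohexadiene, DDQ should abstract hydride from the allylic C5–H to give a cation stabilized by both silyloxy groups (the arenium ion of the product), which loses the C6 proton to form the arene, while the isolated (Z)-alkene and the alkyl silyl ether are inert at 0 °C and lutidine buffers the acidic hydroquinone.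

**Step 10**
Reactants: 21 1,3-bis[(tert-butyldimethylsilyl)oxy]-5-[(8Z,15S)-15-[(tert-butyldimethylsilyl)oxy]heptadec-8-en-1-yl]benzene
Product: 22 hansfordiol G, 5-[(8Z,15S)-15-hydroxyheptadec-8-en-1-yl]benzene-1,3-diol
Conditions: Bu4NF (4 equiv), AcOH (4 equiv), THF, 0 °C to 40 °C
Reagents that add atoms: none
Why: Fluoride-driven cleavage of the Si–O bonds should remove the two aryl and the one alkyl silyl ether without touching the carbinol configuration or the (Z)-alkene, the acetic acid buffer keeping the resorcinol from standing as an oxidizable phenoxide.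

**Compound list**

1 | (S)-1,2-epoxybutane, (2S)-2-ethyloxirane | CC[C@H]1CO1 | starting material
2 | 6-bromohex-1-ene | C=CCCCCBr | starting material
3 | hex-5-enylmagnesium bromide | C=CCCCC[Mg]Br | intermediate (not isolated)
4 | (3S)-dec-9-en-3-ol | CC[C@H](O)CCCCCC=C | intermediate
5 | 3-[(6S)-6-hydroxyoctyl]-1,2,4-trioxolane (ozonide, ring carbon unspecified) | CC[C@H](O)CCCCCC1OCOO1 | intermediate (not isolated)
6 | (7S)-7-hydroxynonanal | CC[C@H](O)CCCCCC=O | intermediate
7 | 9-bromononan-1-ol | OCCCCCCCCCBr | starting material
8 | (9-hydroxynonyl)triphenylphosphonium bromide | OCCCCCCCCC[P+](c1ccccc1)(c1ccccc1)c1ccccc1.[Br-] | intermediate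
9 | sodium 9-(triphenylphosphoranylidene)nonan-1-olate | [Na+].[O-]CCCCCCCCC=P(c1ccccc1)(c1ccccc1)c1ccccc1 | intermediate (not isolated)
10 | (9Z,16S)-octadec-9-ene-1,16-diol | CC[C@H](O)CCCCC/C=C\CCCCCCCCO | intermediate
11 | (9Z,16S)-16-hydroxyoctadec-9-enal | CC[C@H](O)CCCCC/C=C\CCCCCCCC=O | intermediate
12 | 1-(triphenylphosphoranylidene)propan-2-one | CC(=O)C=P(c1ccccc1)(c1ccccc1)c1ccccc1 | starting material
13 | (3E,12Z,19S)-19-hydroxyhenicosa-3,12-dien-2-one | CC[C@H](O)CCCCC/C=C\CCCCCCC/C=C/C(C)=O | intermediate
14 | dimethyl malonate | COC(=O)CC(=O)OC | starting material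
15 | dimethyl 2-[(12Z,19S)-19-hydroxy-2-oxohenicos-12-en-4-yl]propanedioate (C4 unspecified) | CC[C@H](O)CCCCC/C=C\CCCCCCCC(CC(C)=O)C(C(=O)OC)C(=O)OC | intermediate (not isolated)
16 | methyl 2-[(8Z,15S)-15-hydroxyheptadec-8-en-1-yl]-4,6-dioxocyclohexane-1-carboxylate (ring centres unspecified; present as its sodium enolate) | CC[C@H](O)CCCCC/C=C\CCCCCCCC1CC(=O)CC(=O)C1C(=O)OC | intermediate (not isolated)
17 | 2-[(8Z,15S)-15-hydroxyheptadec-8-en-1-yl]-4,6-dioxocyclohexane-1-carboxylic acid | CC[C@H](O)CCCCC/C=C\CCCCCCCC1CC(=O)CC(=O)C1C(=O)O | intermediate (not isolated)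
18 | 5-[(8Z,15S)-15-hydroxyheptadec-8-en-1-yl]cyclohexane-1,3-dione | CC[C@H](O)CCCCC/C=C\CCCCCCCC1CC(=O)CC(=O)C1 | intermediate
19 | 3-[(tert-butyldimethylsilyl)oxy]-5-[(8Z,15S)-15-[(tert-butyldimethylsilyl)oxy]heptadec-8-en-1-yl]cyclohex-2-en-1-one (both C5 epimers) | CC[C@H](O[Si](C)(C)C(C)(C)C)CCCCC/C=C\CCCCCCCC1CC(=O)C=C(O[Si](C)(C)C(C)(C)C)C1 | intermediate (not isolated)
20 | 1,3-bis[(tert-butyldimethylsilyl)oxy]-5-[(8Z,15S)-15-[(tert-butyldimethylsilyl)oxy]heptadec-8-en-1-yl]cyclohexa-1,3-diene (both C5 epimers) | CC[C@H](O[Si](C)(C)C(C)(C)C)CCCCC/C=C\CCCCCCCC1CC(O[Si](C)(C)C(C)(C)C)=CC(O[Si](C)(C)C(C)(C)C)=C1 | intermediate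
21 | 1,3-bis[(tert-butyldimethylsilyl)oxy]-5-[(8Z,15S)-15-[(tert-butyldimethylsilyl)oxy]heptadec-8-en-1-yl]benzene | CC[C@H](O[Si](C)(C)C(C)(C)C)CCCCC/C=C\CCCCCCCc1cc(O[Si](C)(C)C(C)(C)C)cc(O[Si](C)(C)C(C)(C)C)c1 | intermediate
22 | hansfordiol G, 5-[(8Z,15S)-15-hydroxyheptadec-8-en-1-yl]benzene-1,3-diol | CC[C@H](O)CCCCC/C=C\CCCCCCCc1cc(O)cc(O)c1 | target

**Step count**

Total steps: 10. Longest linear sequence: 9 steps (steps 1, 2, 4, 5, 6, 7, 8, 9, 10 from (S)-1,2-epoxybutane); step 3 is a one-step side branch.

**Steps most likely to fail, with fallbacks**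

Step 9. The enol silyl groups may be hydrolysed by the acidic hydroquinone before hydride transfer, which would return the dione. DDQ may also add to the electron-rich diene at carbon or oxygen instead of dehydrogenating it. The fallback sets out from 18 and comes back at 22. Silylation of 18 with TBSCl (2.2 equiv) and imidazole in DMF should stop at the vinylogous silyl ester 19, which is isolated in this variant. Kinetic deprotonation at the carbon next to the ketone with LiN(iPr)2 in THF at −78 °C and trapping with PhSeBr should give 3-[(tert-butyldimethylsilyl)oxy]-5-[(8Z,15S)-15-[(tert-butyldimethylsilyl)oxy]heptadec-8-en-1-yl]-6-(phenylselanyl)cyclohex-2-en-1-one F1. Oxidation with H2O2 and pyridine in CH2Cl2 at 0 °C should trigger selenoxide syn-elimination towards C5, and the resulting cross-conjugated dienone tautomerizes to 3-[(tert-butyldimethylsilyl)oxy]-5-[(8Z,15S)-15-[(tert-butyldimethylsilyl)oxy]heptadec-8-en-1-yl]phenol F2. Treatment with Bu4NF and AcOH as in step 10 then gives 22. This is the known selenenylation and selenoxide elimination route from 3-oxygenated cyclohexenones to resorcinol monoethers, and hydrogen peroxide leaves the isolated alkene alone.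

Step 7. The enolizable enone may be deconjugated or self-condensed by methoxide in competition with conjugate addition, or the Michael addition may reverse before ring closure. The fallback sets out from 11 and comes back at 16, and hence at 18. A Wittig reaction of 11 with methyl (triphenylphosphoranylidene)acetate in THF at reflux should give methyl (2E,11Z,18S)-18-hydroxyicosa-2,11-dienoate F3. Methyl acetoacetate and NaOMe in MeOH at reflux should add to this less acidic acceptor to give dimethyl 2-acetyl-3-[(8Z,15S)-15-hydroxyheptadec-8-en-1-yl]pentanedioate F4, which is not isolated. Its methyl ketone enolate closes onto the chain ester to give the same cyclic keto ester 16. Saponification and acid decarboxylation as in step 7 then deliver 18. The roles of donor and acceptor are exchanged, but ring A is still grown on the chain.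

Step 4. Proton transfer from the free hydroxyl may quench the ylide, and oxaphosphetane equilibration may erode the Z selectivity. The fallback sets out from 1 and comes back at 10, making the alkene by semi-hydrogenation instead of olefination.
- Lithium hex-1-ynide (hex-1-yne, n-BuLi) with BF3·OEt2 in THF at −78 °C should open 1 at CH2 to give (3S)-dec-5-yn-3-ol F5.
- KH in 1,3-diaminopropane should move the triple bond to the chain terminus (alkyne zipper) without touching the alkoxide-protected carbinol, giving (3S)-dec-9-yn-3-ol F6.
- 8-Bromooctan-1-ol is protected with 3,4-dihydro-2H-pyran and pyridinium p-toluenesulfonate as 2-[(8-bromooctyl)oxy]oxane F7.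
- The dianion of F6 (n-BuLi, 2.1 equiv, THF–HMPA, −40 °C to 20 °C) is alkylated with F7 to give (3S)-18-(oxan-2-yloxy)octadec-9-yn-3-ol F8.
- Pyridinium p-toluenesulfonate in MeOH should release (16S)-octadec-9-yne-1,16-diol F9.
- Hydrogenation over Pd/CaCO3 poisoned with Pb(OAc)2 and quinoline in EtOAc should give 10 by syn addition.

**Further compounds**

F1 | step 9 | 3-[(tert-butyldimethylsilyl)oxy]-5-[(8Z,15S)-15-[(tert-butyldimethylsilyl)oxy]heptadec-8-en-1-yl]-6-(phenylselanyl)cyclohex-2-en-1-one | CC[C@H](O[Si](C)(C)C(C)(C)C)CCCCC/C=C\CCCCCCCC1CC(O[Si](C)(C)C(C)(C)C)=CC(=O)C1[Se]c1ccccc1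
F2 | step 9 | 3-[(tert-butyldimethylsilyl)oxy]-5-[(8Z,15S)-15-[(tert-butyldimethylsilyl)oxy]heptadec-8-en-1-yl]phenol | CC[C@H](O[Si](C)(C)C(C)(C)C)CCCCC/C=C\CCCCCCCc1cc(O)cc(O[Si](C)(C)C(C)(C)C)c1
F3 | step 7 | methyl (2E,11Z,18S)-18-hydroxyicosa-2,11-dienoate | CC[C@H](O)CCCCC/C=C\CCCCCCC/C=C/C(=O)OC
F4 | step 7 | dimethyl 2-acetyl-3-[(8Z,15S)-15-hydroxyheptadec-8-en-1-yl]pentanedioate | CC[C@H](O)CCCCC/C=C\CCCCCCCC(CC(=O)OC)C(C(C)=O)C(=O)OC
F5 | step 4 | (3S)-dec-5-yn-3-ol | CC[C@H](O)CC#CCCCC
F6 | step 4 | (3S)-dec-9-yn-3-ol | CC[C@H](O)CCCCCC#C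
F7 | step 4 | 2-[(8-bromooctyl)oxy]oxane | BrCCCCCCCCOC1CCCCO1
F8 | step 4 | (3S)-18-(oxan-2-yloxy)octadec-9-yn-3-ol | CC[C@H](O)CCCCCC#CCCCCCCCCOC1CCCCO1
F9 | step 4 | (16S)-octadec-9-yne-1,16-diol | CC[C@H](O)CCCCCC#CCCCCCCCCO
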